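How much Z, as a percentage of the X charged, stands in the flask at the asked time, and which change raises it most?

all flasks: Q 120 mM (held)
- larch: X 0.70 M; run made earlier
- maple: X 1 M; run made earlier
- flask: X 1.4 M; time 8.0 min

| larch: time / min | larch: Z / % | maple: time / min | maple: Z / % |
|---|---|---|---|
| 0.333 | 0 | 0.417 | 1.2 |
| 1.00 | 2.8 | 0.667 | 0 |
| 1.50 | 1.6 | 1.00 | 0.6 |
| 2.50 | 8.5 | 2.00 | 4.4 |
| 4.00 | 12.8 | 3.00 | 4.9 |
| 5.00 | 15.8 | 5.00 | 10.5 |

(readings scatter by 1 percentage point)

- solid, in amounts per volume of the solution: X
- at the start none of X is in solution
- at the start none of Q is in solution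

1. Z at 8.0 min, in percent of the X charged
2. the change that raises the amount of Z at 8.0 min, in percent of the X charged most ("none" if none brings more than 2 percentage points) (noon / summer / midnight / winter / none)
3. amount of Z at 8.0 min, in percent of the X charged, after summer

- noon: doubling the transfer coefficient of Q, all else as stated
- summer: doubling the saturation concentration of Q, all else as stated
- midnight: doubling the dissolution coefficient of X, all else as stated
- winter: doubling the solubility of X, all else as stated

The first setting is the charge of X. Converted to concentration, the last larch reading is cZ = 0.111 M and the last maple reading, at the same time, 0.105 M, although maple holds 1.43 times the X of larch. So between these two charges, within the scatter of the readings, cZ does not grow with the charge, and I read Z as forming at zero order in solid X. Their mean over that time is 0.0216 M min⁻¹, and this molar pace, the cZ formed per minute of run, read from both charges together, is what I carry. My reckoning for the flask is 0.172 M, or 12.3% of its charge.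

Next come the four changes. If Z forms from dissolved X and dissolved Q, each standing at a steady level, then by hand summer and winter each double the pace and give 24.6%, and I cannot separate them. By hand, noon and midnight quicken the supply into solution, and I put no number on either.

The forecast, which allows for a lag, says 12.6%, summer, and 24.5% after it, adding: “The runs never varied Q, so this is inferred, not shown”.

The flask gives 13.1%, and summer is best, gaining 9.2 percentage points to reach 22.3%, with winter at 7.2 points, noon at 2.9 points and midnight at 1.4 points.

    E + D → Z (k = 2.30 M⁻¹ min⁻¹)
    X ⇌ E, rate k2*(cs2 - [E]) while solid is left; crystals form when [E] > cs2 (solubility = 0.240 M, k = 0.900 min⁻¹)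
    Q ⇌ D, rate k3*(csat - [D]) (kL = 2.80 min⁻¹)
    D → J (k = 1.20 min⁻¹)
    2 D → G (k = 3.30 M⁻¹ min⁻¹)
    E + Z → L (k = 0.280 M⁻¹ min⁻¹)

The carried pace gives 49.3% of Z for the neighbour charged with 0.35 M, which holds 49.0% of Z. In the flask at 8.00 min, dissolved Q, which is D, has a half-life of 0.58 min by the step to J and 1.5 min by the step to Z, so that step to J uses D 2.7 times as fast. In that flask cD reads 0.0702 M at 0.800 min and 0.0685 M at 8.00 min.

The runs were computed for an exercise.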